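Choose the set-up of the next run by following one molecule of intermediate to its fork.

    starting material + partner → intermediate (k1 = 3.02 M⁻¹ min⁻¹)
    intermediate → target (k2 = 0.0165 min⁻¹)
    intermediate → side product (k3 = 0.0428 min⁻¹)

| setting | amber | green | grey | red |
|---|---|---|---|---|
| starting material | 0.010 M | 0.010 M (fed, over 12.0 min) | 0.010 M | 0.010 M |
| partner | 10.0 mM | 10.0 mM | 10.0 mM (fed, over 12.0 min) | 10.0 mM |
| time | 15 min | 15 min | 15 min |  |
| remark | everything together in a closed stirred flask, run for 15 min | a stirred flask in which starting material is dosed at a steady rate over 12.0 min without added volume, worked up at 15 min | a stirred flask in which partner is dosed at a steady rate over 12.0 min without added volume, worked up at 15 min | a single well-mixed tank run continuously and read at steady state, 15 min in it on average |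

- the set-up with the highest amount of intermediate at the outlet or at the end, in percent of the starting material put in ("none" if the first two lie within 2 percentage points) (amber / green / grey / red / none)
- amount of intermediate at the outlet or at the end, in percent of the starting material put in, amber
- amount of intermediate at the outlet or at the end, in percent of the starting material put in, green
- amount of intermediate at the outlet or at the end, in percent of the starting material put in, grey
- amount of intermediate at the outlet or at the end, in percent of the starting material put in, red

- the stated concentrations are those of everything mixed, before any reaction; amounts are the same in each set-up
- the feed brings no volume worth counting
- run time (amber): 15 min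

**Lifetime at fork.** A molecule of intermediate leaves by the step to target or the step to side product, both first order, and so its mean lifetime, one over the sum of the two constants, is 16.9 min. Over a time t in a closed flask, it survives with chance exp(-t/lifetime). In a tank with mean stay t, the chance is 1/(1+t/lifetime).

**Amber reckoned.** With equal charges, 31.2% of the starting material has reacted in amber by 15 min. A molecule made mid-run in amber has 7.50 min to survive, a chance of 0.641, which gives an estimate of 20.0%. Making in amber runs faster early than late, so this estimate leans high.

**Red reckoned.** The balance of the red tank gives 25.3% reacted, less than amber. The survival chance in red is 0.529, also lower than amber's mid-run chance, which gives 13.4% for red.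

**Dosed flasks.** Green and grey should read alike, because the rate is symmetric in two equal charges. Their molecules are made later, yet their rate starts from zero, and the hand reckoning stops there. The next run is provisionally charged as amber.

**The forecast.** It names amber, with amber 19.5%, green 15.5%, grey 15.5% and red 13.4%, its amber figure lying below the hand figure. Its grounds: “dosing starves the second-order step”.

**The result.** The best set-up is amber, with amber 19.5%, green 15.4%, grey 15.4% and red 13.4%. The intermediate's half-life under both exits, 11.7 min, is shorter than the 23 min half-life of the starting material in amber by step 1 alone with the partner as charged, and amber's 19.5% is 0.625 of the 31.2% reacted. In green, the selectivity for target, 0.278, turns 1.56% of target into 5.60% of intermediate lost, so green made 21.0% and kept 0.733 of it.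

(All constants were drawn at random within sensible limits; the run is a simulation.)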